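The vessel is closed, stirred and isothermal, and you want to know what two changes of charge do to its rate at one fixed conversion.

| setting | Tuesday's | Monday's | flask |
|---|---|---|---|
| starting material | 0.025 M | 0.038 M | 0.050 M |
| second substrate | 0.055 M | 0.055 M | 0.0550 M |
| enzyme | 12 µM | 12 µM | 12 µM |
| remark | run made earlier | run made earlier |  |

- Tuesday's (time / min: product / %, starting material / %): 0.167: 0.9, 98.9; 0.333: 1.6, 98.3; 0.667: 3.1, 97.2; 1.00: 3.7, 95.7; 1.33: 5.2, 95.3; 2.00: 6.8, 93.5; 2.50: 7.4, 92.6
- Monday's (time / min: product / %, starting material / %): 0.200: 0.4, 99.3; 0.333: 1.4, 98.4; 0.417: 2.2, 98.4; 0.667: 3.2, 97.3; 1.00: 3.8, 96.1; 1.50: 4.9, 95.0; 2.50: 6.7, 92.5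

(scatter of a reading: 0.3 percentage points)

- factor on the rate of making product when 5.0% of the starting material are converted if second substrate is charged twice over
- factor on the rate when 5.0% of the starting material are converted if enzyme is charged at 60 µM instead

Watch the rate and nothing else. In fractions of the charge, the two runs together read 0.0472 min⁻¹ over the first 0.667 min, and 0.0220 min⁻¹ from 1.00 min to 2.50 min, a stretch that straddles the conversion asked about. Their ratio reads 2.15; call it S, the slowing factor, the early rate over the rate near that conversion. Loss of starting material gives a factor of 1.05, less than S, so something else does the rest of the slowing.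

My own reckoning supposes that this slowing runs on the clock. The flask at 12 µM of enzyme then arrives at 5.0% already slowed by S. At 60 µM, the early rate gets there in about 0.212 min, sooner than 1.00 min, so on this supposition I count it at its early rate. In powers of ten, the charge adds 0.699 and S adds 0.332, which makes 1.03, a factor of 10.7. For second substrate, no run changes the charge, so this part is a guess: if the rate is first order in it, I put the factor somewhere from 2 to 4.30.

The forecast gives 2.2 and 6, with the remark “The data cannot firmly separate these”; its enzyme factor stands below mine.

The simulation gives 2.81 and 10.2.

    starting material + enzyme ⇌ starting complex (K = 6.80 M⁻¹, k = 3400 M⁻¹ s⁻¹)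
    second substrate + starting complex ⇌ ternary complex (K = 11.0 M⁻¹, k = 1700 M⁻¹ s⁻¹)
    ternary complex → enzyme + product (k = 33.0 s⁻¹)
    enzyme ⇌ dormant form (K = 3.30, k = 0.0200 s⁻¹)

The flask at 60 µM of enzyme gains 2.04 over plain proportion, where S read 2.15. That gain shows as an apparent order in enzyme of 1.7 at 5.0% in this flask. The simulated run without the return of ternary complex to second substrate + starting complex brings that order to 1.2. The simulated run without the return of starting complex to starting material + enzyme, the largest single effect of these two, brings it to 1.0.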